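**Retrosynthetic overview**

1. Target 21 ← epoxy alcohol 20 (Dess–Martin) ← allylic alcohol 19 (hydroxyl-directed epoxidation) ← bis-angelate enone 18 (Luche). The oxirane is the last ring formed, syn to a transient C2–OH and therefore cis to the C4 side chain.
2. 18 ← enone alcohol 13 by Mitsunobu inversion at C3′ with angelic acid, enolate hydroxylation at C3 anti to the C4 substituent, and acylation.
3. 13 ← bridged silyl enol ether 10 by methylenation of the C2′ ketone and Saegusa–Ito oxidation with desilylation.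
4. 10 ← acyclic silaketal triene 9 by a silicon-tethered type 2 intramolecular Diels–Alder reaction that forms C3–C4 and C5–C6 together and closes the carbocycle, the first ring formed. Enabling feature: the oxygen on ring carbon C2 and the oxygen on side-chain carbon C3′ are joined through C2–C3–C4–C2′–C3′, so one silicon atom can tie diene and dienophile; C2′ (C=CH2 in the target) is carried as a ketone that activates C4=C5.
5. 9 ← 3-methylbut-3-en-2-one + i-Pr2Si(OTf)2 + hydroxy enone 6 ← methyl (R)-glycidate (three steps).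

Key step: step 5

Remark: ring atoms are numbered as in 7-oxabicyclo[4.1.0]heptane (C1 methyl-bearing oxirane carbon, C2 ketone, C3 CH–O, C4 CH with the side chain, C5 CH2, C6 oxirane CH) and the side chain as C1′ (=CH2) to C7′. Both enantiomers of methyl glycidate, angelic acid and i-Pr2Si(OTf)2 are assumed to be purchased.

**Route**

Step 1
Reactants: 1 methyl (2R)-oxirane-2-carboxylate; 2 (2-methylprop-1-en-1-yl)magnesium bromide
Product: 3 methyl (2R)-2-hydroxy-5-methylhex-4-enoate
Conditions: 2 (1.5 equiv), CuI (10 mol %), THF, −40 → −20 °C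
Reagents that add atoms: none
Why: Copper-catalysed SN2 opening of the glycidic ester by the alkenyl Grignard reagent (organocuprate epoxide opening) occurs at the unsubstituted oxirane carbon, so the stereocentre is untouched and becomes the (R) carbinol.

Step 2
Reactants: 3 methyl (2R)-2-hydroxy-5-methylhex-4-enoate
Product: 4 (2R)-2-hydroxy-N-methoxy-N,5-dimethylhex-4-enamide
Conditions: MeNH(OMe)·HCl, i-PrMgCl, THF, −20 → 0 °C
Reagents that add atoms: N,O-dimethylhydroxylamine hydrochloride, CNOC.Cl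
Why: Aminolysis of the methyl ester by the chloromagnesium amide (Weinreb amide formation) runs at low temperature on the magnesium alkoxide and leaves the carbinol centre unchanged.

Step 3
Reactants: 4 (2R)-2-hydroxy-N-methoxy-N,5-dimethylhex-4-enamide; 5 vinylmagnesium bromide
Product: 6 (4R)-4-hydroxy-7-methylocta-1,6-dien-3-one
Conditions: 5 (3 equiv), THF, −78 → 0 °C; inverse quench into cold aq. NaHSO4
Reagents that add atoms: none
Why: Weinreb ketone synthesis, in which the first equivalent of Grignard reagent deprotonates the hydroxyl and the second adds only once because the chelated tetrahedral intermediate survives until the acidic quench, which also keeps the liberated amine from adding to the vinyl ketone.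

Step 4
Reactants: 7 3-methylbut-3-en-2-one; 6 (4R)-4-hydroxy-7-methylocta-1,6-dien-3-one
Product: 9 (4R)-7-methyl-4-({[(3-methylbuta-1,3-dien-2-yl)oxy]di(propan-2-yl)silyl}oxy)octa-1,6-dien-3-one, via dienyl silyl triflate 8 (not isolated)
Conditions: 7, i-Pr2Si(OTf)2 (1.05 equiv), Et3N, CH2Cl2, −78 °C; then 6, Et3N, −78 → 0 °C
Reagents that add atoms: diisopropylsilyl bis(trifluoromethanesulfonate), CC(C)[Si](OS(=O)(=O)C(F)(F)F)(OS(=O)(=O)C(F)(F)F)C(C)C
Why: Soft enolization and O-silylation of the enone at its only enolizable position (the acetyl methyl) gives the 2-silyloxy diene as a silyl triflate, whose remaining Si–OTf bond is displaced by the secondary alcohol (unsymmetrical silaketal formation) without touching the stereocentre.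

Step 5
Reactants: 9 (4R)-7-methyl-4-({[(3-methylbuta-1,3-dien-2-yl)oxy]di(propan-2-yl)silyl}oxy)octa-1,6-dien-3-one
Product: 10 (5R,7R)-10-methyl-5-(3-methylbut-2-en-1-yl)-3,3-di(propan-2-yl)-2,4-dioxa-3-silabicyclo[5.3.1]undec-1(10)-en-6-one
Conditions: PhMe (0.01 M), BHT (cat.), 130 °C, sealed tube
Reagents that add atoms: none
Why: A thermal, concerted but asynchronous [4+2] cycloaddition in which the electron-rich 2-silyloxy diene (C3=C2–C1=C6) adds across the ketone-activated C4=C5 bond and forms C3–C4 and C5–C6 in one event; the closest known reaction type is the silicon-tethered type 2 intramolecular Diels–Alder reaction of 2-silyloxy dienes, which gives bridgehead silyl enol ethers. The cyclohexene ring closes by [4+2] cycloaddition and the same two bonds close the eight-membered dioxasila ring, so a bicyclo[5.3.1]undec-1(10)-ene results (bridged, because the tether enters the diene at its 2-position). Regioselectivity is the first need: untethered 2-silyloxy dienes place an acyl group 1,4 to the oxygen, but the five-atom O–Si–O–C3′–C2′ tether can hold the acyl-bearing carbon only over C3, which enforces the 1,3 relation of C2–O and C4 that the target requires. The one new stereocentre (C4) is controlled by the carbinol centre C3′ next to the activating ketone: the ketone must be endo, the enone is expected to react s-cis, the C3′–O bond must point toward the diene, and of the two positions left on C3′ the prenyl CH2 should take the one eclipsing C=O on the open outer face rather than the one pressed against C4–H, which selects the diene face that pairs (R)-C3′ with the target configuration at C4. Chemoselectivity follows from activation, since only the vinyl ketone is a competent dienophile, and high dilution suppresses intermolecular cycloaddition.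

Step 6
Reactants: 10 (5R,7R)-10-methyl-5-(3-methylbut-2-en-1-yl)-3,3-di(propan-2-yl)-2,4-dioxa-3-silabicyclo[5.3.1]undec-1(10)-en-6-one
Product: 11 (5R,7R)-10-methyl-6-methylidene-5-(3-methylbut-2-en-1-yl)-3,3-di(propan-2-yl)-2,4-dioxa-3-silabicyclo[5.3.1]undec-1(10)-ene
Conditions: Cp2TiMe2 (3 equiv), PhMe/THF, 70 °C, dark
Reagents that add atoms: dimethyltitanocene Cp2TiMe2, C[Ti](C)(C1C=CC=C1)C1C=CC=C1
Why: Petasis methylenation through Cp2Ti=CH2 and an oxatitanacyclobutane is non-basic, so the α-silyloxy stereocentre is not epimerized and the silyl enol ether and silaketal stay intact.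

Step 7
Reactants: 11 (5R,7R)-10-methyl-6-methylidene-5-(3-methylbut-2-en-1-yl)-3,3-di(propan-2-yl)-2,4-dioxa-3-silabicyclo[5.3.1]undec-1(10)-ene
Product: 13 (5R)-5-[(3R)-3-hydroxy-6-methylhepta-1,5-dien-2-yl]-2-methylcyclohex-2-en-1-one, via acetoxysilyl ether 12 (not isolated)
Conditions: Pd(OAc)2 (1.1 equiv), MeCN, 25 °C; then HF·pyridine, THF, 0 °C
Reagents that add atoms: none
Why: Saegusa–Ito oxidation, in which palladium diacetate turns the silyl enol ether into a divalent palladium enolate at C1 and β-hydride elimination toward the ring CH2 (C6) gives the conjugated 2-methylcyclohex-2-enone while the tether opens to an acetoxysilyl ether that fluoride removes; C4 and C3′ are not affected.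

Step 8
Reactants: 13 (5R)-5-[(3R)-3-hydroxy-6-methylhepta-1,5-dien-2-yl]-2-methylcyclohex-2-en-1-one; 14 (2Z)-2-methylbut-2-enoic acid (angelic acid)
Product: 15 (3S)-6-methyl-2-[(1R)-4-methyl-5-oxocyclohex-3-en-1-yl]hepta-1,5-dien-3-yl (2Z)-2-methylbut-2-enoate
Conditions: 14 (1.5 equiv), PPh3, DIAD, PhMe, 0 → 25 °C
Reagents that add atoms: none
Why: Mitsunobu esterification displaces the allylic oxyphosphonium by angelate in an SN2 sense, inverting C3′ from (R) to (S), and the neutral conditions without nucleophilic amine should preserve the Z geometry of the acid.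

Step 9
Reactants: 15 (3S)-6-methyl-2-[(1R)-4-methyl-5-oxocyclohex-3-en-1-yl]hepta-1,5-dien-3-yl (2Z)-2-methylbut-2-enoate
Product: 16 (3S)-2-[(1S,6S)-6-hydroxy-4-methyl-5-oxocyclohex-3-en-1-yl]-6-methylhepta-1,5-dien-3-yl (2Z)-2-methylbut-2-enoate
Conditions: LiN(SiMe3)2 (1.15 equiv), THF, −78 °C; then 2-(phenylsulfonyl)-3-phenyloxaziridine, −78 °C
Reagents that add atoms: 2-(phenylsulfonyl)-3-phenyloxaziridine, O=S(=O)(N1OC1c1ccccc1)c1ccccc1
Why: Kinetic deprotonation gives the cross-conjugated α′-enolate (the ketone is far more acidic than the ester), and electrophilic enolate hydroxylation by the N-sulfonyloxaziridine should occur on the face anti to the adjacent C4 substituent, setting C3 trans to the side chain.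

Step 10
Reactants: 16 (3S)-2-[(1S,6S)-6-hydroxy-4-methyl-5-oxocyclohex-3-en-1-yl]-6-methylhepta-1,5-dien-3-yl (2Z)-2-methylbut-2-enoate; 14 (2Z)-2-methylbut-2-enoic acid
Product: 18 (1S,6S)-3-methyl-6-[(3S)-6-methyl-3-{[(2Z)-2-methylbut-2-enoyl]oxy}hepta-1,5-dien-2-yl]-2-oxocyclohex-3-en-1-yl (2Z)-2-methylbut-2-enoate, via mixed anhydride 17 (not isolated)
Conditions: 14, 2,4,6-trichlorobenzoyl chloride, Et3N, PhMe, 25 °C; then 16, 75 °C
Reagents that add atoms: none
Why: Yamaguchi-type acylation through the mixed anhydride, which is attacked at the less hindered angeloyl carbonyl, gives the ester with retention at C3, and leaving out nucleophilic catalysts should avoid Z to E isomerization.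

Step 11
Reactants: 18 (1S,6S)-3-methyl-6-[(3S)-6-methyl-3-{[(2Z)-2-methylbut-2-enoyl]oxy}hepta-1,5-dien-2-yl]-2-oxocyclohex-3-en-1-yl (2Z)-2-methylbut-2-enoate
Product: 19 (1S,2S,6S)-2-hydroxy-3-methyl-6-[(3S)-6-methyl-3-{[(2Z)-2-methylbut-2-enoyl]oxy}hepta-1,5-dien-2-yl]cyclohex-3-en-1-yl (2Z)-2-methylbut-2-enoate
Conditions: NaBH4, CeCl3·7H2O, MeOH, −78 °C
Reagents that add atoms: none
Why: Luche 1,2-reduction, in which axial hydride delivery to the half-chair enone with both C3 and C4 substituents equatorial should give the equatorial alcohol (C2–OH trans to the C3 ester and cis to the C4 side chain) while the esters are not reduced at −78 °C.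

Step 12
Reactants: 19 (1S,2S,6S)-2-hydroxy-3-methyl-6-[(3S)-6-methyl-3-{[(2Z)-2-methylbut-2-enoyl]oxy}hepta-1,5-dien-2-yl]cyclohex-3-en-1-yl (2Z)-2-methylbut-2-enoate
Product: 20 (1R,2R,3S,4S,6S)-2-hydroxy-1-methyl-4-[(3S)-6-methyl-3-{[(2Z)-2-methylbut-2-enoyl]oxy}hepta-1,5-dien-2-yl]-7-oxabicyclo[4.1.0]heptan-3-yl (2Z)-2-methylbut-2-enoate
Conditions: VO(acac)2 (5 mol %), t-BuOOH, CH2Cl2, 0 → 25 °C
Reagents that add atoms: tert-butyl hydroperoxide, CC(C)(C)OO
Why: Vanadium-catalysed hydroxyl-directed epoxidation delivers oxygen to C1=C6 from the face of the C2 hydroxyl, which sets C1 and C6 with the oxirane cis to the C4 side chain, and the other alkenes carry no free hydroxyl and should not be attacked.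

Step 13
Reactants: 20 (1R,2R,3S,4S,6S)-2-hydroxy-1-methyl-4-[(3S)-6-methyl-3-{[(2Z)-2-methylbut-2-enoyl]oxy}hepta-1,5-dien-2-yl]-7-oxabicyclo[4.1.0]heptan-3-yl (2Z)-2-methylbut-2-enoate
Product: 21 (1S,3S,4S,6S)-1-methyl-4-[(3S)-6-methyl-3-{[(2Z)-2-methylbut-2-enoyl]oxy}hepta-1,5-dien-2-yl]-2-oxo-7-oxabicyclo[4.1.0]heptan-3-yl (2Z)-2-methylbut-2-enoate
Conditions: Dess–Martin periodinane, NaHCO3, CH2Cl2, 0 → 25 °C
Reagents that add atoms: none
Why: Dess–Martin oxidation of the secondary alcohol to the ketone under buffered, non-basic conditions leaves the epoxide, the esters and the epimerizable C3 centre untouched.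

**Compound list**

1 | methyl (2R)-oxirane-2-carboxylate | COC(=O)[C@H]1CO1 | starting material
2 | (2-methylprop-1-en-1-yl)magnesium bromide | CC(C)=C[Mg]Br | starting material
3 | methyl (2R)-2-hydroxy-5-methylhex-4-enoate | COC(=O)[C@H](O)CC=C(C)C | intermediate
4 | (2R)-2-hydroxy-N-methoxy-N,5-dimethylhex-4-enamide | CON(C)C(=O)[C@H](O)CC=C(C)C | intermediate
5 | vinylmagnesium bromide | C=C[Mg]Br | starting material
6 | (4R)-4-hydroxy-7-methylocta-1,6-dien-3-one | C=CC(=O)[C@H](O)CC=C(C)C | intermediate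
7 | 3-methylbut-3-en-2-one | CC(=O)C(C)=C | starting material
8 | [(3-methylbuta-1,3-dien-2-yl)oxy]di(propan-2-yl)silyl trifluoromethanesulfonate | C=C(C)C(=C)O[Si](C(C)C)(C(C)C)OS(=O)(=O)C(F)(F)F | intermediate (not isolated)
9 | (4R)-7-methyl-4-({[(3-methylbuta-1,3-dien-2-yl)oxy]di(propan-2-yl)silyl}oxy)octa-1,6-dien-3-one | C=CC(=O)[C@@H](CC=C(C)C)O[Si](C(C)C)(C(C)C)OC(=C)C(C)=C | intermediate
10 | (5R,7R)-10-methyl-5-(3-methylbut-2-en-1-yl)-3,3-di(propan-2-yl)-2,4-dioxa-3-silabicyclo[5.3.1]undec-1(10)-en-6-one | CC1=C2C[C@@H](CC1)C(=O)[C@@H](CC=C(C)C)O[Si](C(C)C)(C(C)C)O2 | intermediate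
11 | (5R,7R)-10-methyl-6-methylidene-5-(3-methylbut-2-en-1-yl)-3,3-di(propan-2-yl)-2,4-dioxa-3-silabicyclo[5.3.1]undec-1(10)-ene | CC1=C2C[C@@H](CC1)C(=C)[C@@H](CC=C(C)C)O[Si](C(C)C)(C(C)C)O2 | intermediate
12 | acetoxy{[(3R)-6-methyl-2-[(1R)-4-methyl-5-oxocyclohex-3-en-1-yl]hepta-1,5-dien-3-yl]oxy}di(propan-2-yl)silane | CC1=CC[C@H](CC1=O)C(=C)[C@@H](CC=C(C)C)O[Si](C(C)C)(C(C)C)OC(C)=O | intermediate (not isolated)
13 | (5R)-5-[(3R)-3-hydroxy-6-methylhepta-1,5-dien-2-yl]-2-methylcyclohex-2-en-1-one | CC1=CC[C@H](CC1=O)C(=C)[C@H](O)CC=C(C)C | intermediate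
14 | (2Z)-2-methylbut-2-enoic acid (angelic acid) | C/C=C(/C)C(=O)O | starting material
15 | (3S)-6-methyl-2-[(1R)-4-methyl-5-oxocyclohex-3-en-1-yl]hepta-1,5-dien-3-yl (2Z)-2-methylbut-2-enoate | CC1=CC[C@H](CC1=O)C(=C)[C@@H](OC(=O)/C(C)=C\C)CC=C(C)C | intermediate
16 | (3S)-2-[(1S,6S)-6-hydroxy-4-methyl-5-oxocyclohex-3-en-1-yl]-6-methylhepta-1,5-dien-3-yl (2Z)-2-methylbut-2-enoate | CC1=CC[C@H]([C@H](O)C1=O)C(=C)[C@@H](OC(=O)/C(C)=C\C)CC=C(C)C | intermediate
17 | (2Z)-2-methylbut-2-enoic 2,4,6-trichlorobenzoic anhydride | C/C=C(/C)C(=O)OC(=O)c1c(Cl)cc(Cl)cc1Cl | intermediate (not isolated)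
18 | (1S,6S)-3-methyl-6-[(3S)-6-methyl-3-{[(2Z)-2-methylbut-2-enoyl]oxy}hepta-1,5-dien-2-yl]-2-oxocyclohex-3-en-1-yl (2Z)-2-methylbut-2-enoate | CC1=CC[C@H]([C@H](OC(=O)/C(C)=C\C)C1=O)C(=C)[C@@H](OC(=O)/C(C)=C\C)CC=C(C)C | intermediate
19 | (1S,2S,6S)-2-hydroxy-3-methyl-6-[(3S)-6-methyl-3-{[(2Z)-2-methylbut-2-enoyl]oxy}hepta-1,5-dien-2-yl]cyclohex-3-en-1-yl (2Z)-2-methylbut-2-enoate | CC1=CC[C@H]([C@H](OC(=O)/C(C)=C\C)[C@H]1O)C(=C)[C@@H](OC(=O)/C(C)=C\C)CC=C(C)C | intermediate
20 | (1R,2R,3S,4S,6S)-2-hydroxy-1-methyl-4-[(3S)-6-methyl-3-{[(2Z)-2-methylbut-2-enoyl]oxy}hepta-1,5-dien-2-yl]-7-oxabicyclo[4.1.0]heptan-3-yl (2Z)-2-methylbut-2-enoate | C=C([C@H](CC=C(C)C)OC(=O)/C(C)=C\C)[C@@H]1C[C@@H]2O[C@]2(C)[C@H](O)[C@H]1OC(=O)/C(C)=C\C | intermediate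
21 | (1S,3S,4S,6S)-1-methyl-4-[(3S)-6-methyl-3-{[(2Z)-2-methylbut-2-enoyl]oxy}hepta-1,5-dien-2-yl]-2-oxo-7-oxabicyclo[4.1.0]heptan-3-yl (2Z)-2-methylbut-2-enoate | C=C([C@H](CC=C(C)C)OC(=O)/C(C)=C\C)[C@@H]1C[C@@H]2O[C@]2(C)C(=O)[C@H]1OC(=O)/C(C)=C\C | target

**Totals and risks**

Total step count: 13. Longest linear sequence: 13 steps (from 1); compounds 2, 5, 7 and 14 are purchased and enter directly.

Steps most likely to fail:

Step 5. Face selection of the diene by the tether stereocentre may be weak, or reversed if the enone reacts through its s-trans rotamer. The fallback runs the relay in the mirror-image sense and replaces the invertive esterification by a retentive one; it sets out from 2 (with 5, 7 and 14) and comes back at 18. Purchased methyl (2S)-oxirane-2-carboxylate F1 is opened with 2 as in step 1 to methyl (2S)-2-hydroxy-5-methylhex-4-enoate F2. This is taken as in steps 2 and 3 to (2S)-2-hydroxy-N-methoxy-N,5-dimethylhex-4-enamide F3 and (4S)-4-hydroxy-7-methylocta-1,6-dien-3-one F4, and silaketal formation with 8 gives the (4S) triene F5. Its cycloaddition would then give the (5S,7R) adduct F6 with the target configuration at C4; methylenation gives the (5S,7R) methylidene compound F7, Saegusa–Ito oxidation the acetoxysilyl ether F8, and HF·pyridine the (3′S) enone alcohol F9. No inversion is needed: the dianion of F9 (2.2 equiv LiN(SiMe3)2) is hydroxylated with the oxaziridine to the (5S,6S) diol F10, and both hydroxyls are acylated in one operation with 14 via 17 to give 18. The two series are diastereomeric from the adduct onward, so a minor isomer can be separated at the stage of 13 or F9.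

Step 7. Palladation of the hindered bridgehead enol ether may be slow, or β-hydride elimination may go toward the methyl group and give the exocyclic enone. The fallback opens the bicycle first and makes the enone by selenoxide elimination; it sets out from 11 and comes back at 13. MeLi (THF, 0 °C) cleaves the enol Si–O bond to the lithium enolate F11, which now carries a methyldi(propan-2-yl)silyl ether on C3′. PhSeBr at −78 °C gives the α-phenylselanyl ketone F12, H2O2/pyridine the selenoxide F13, and syn-elimination the enone silyl ether F14; HF·pyridine then releases 13.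

Step 10. Acylation of the hindered α′-hydroxy enone may be slow, with loss of the Z geometry of the acyl group or epimerization at C3 under the forcing basic conditions. The fallback builds the angelate on the substrate; it sets out from 16 and comes back at 18. Compound 16 is acylated with 2-(diphenoxyphosphoryl)propanoic acid (carbodiimide, CH2Cl2, 0 °C) to the phosphonate ester F15. A Z-selective Horner–Wadsworth–Emmons reaction with acetaldehyde (KN(SiMe3)2, 18-crown-6, THF, −78 °C) then gives 18.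

**Further compounds**

F1 | step 5 | methyl (2S)-oxirane-2-carboxylate | COC(=O)[C@@H]1CO1
F2 | step 5 | methyl (2S)-2-hydroxy-5-methylhex-4-enoate | COC(=O)[C@@H](O)CC=C(C)C
F3 | step 5 | (2S)-2-hydroxy-N-methoxy-N,5-dimethylhex-4-enamide | CON(C)C(=O)[C@@H](O)CC=C(C)C
F4 | step 5 | (4S)-4-hydroxy-7-methylocta-1,6-dien-3-one | C=CC(=O)[C@@H](O)CC=C(C)C
F5 | step 5 | (4S)-7-methyl-4-({[(3-methylbuta-1,3-dien-2-yl)oxy]di(propan-2-yl)silyl}oxy)octa-1,6-dien-3-one | C=CC(=O)[C@H](CC=C(C)C)O[Si](C(C)C)(C(C)C)OC(=C)C(C)=C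
F6 | step 5 | (5S,7R)-10-methyl-5-(3-methylbut-2-en-1-yl)-3,3-di(propan-2-yl)-2,4-dioxa-3-silabicyclo[5.3.1]undec-1(10)-en-6-one | CC1=C2C[C@@H](CC1)C(=O)[C@H](CC=C(C)C)O[Si](C(C)C)(C(C)C)O2
F7 | step 5 | (5S,7R)-10-methyl-6-methylidene-5-(3-methylbut-2-en-1-yl)-3,3-di(propan-2-yl)-2,4-dioxa-3-silabicyclo[5.3.1]undec-1(10)-ene | CC1=C2C[C@@H](CC1)C(=C)[C@H](CC=C(C)C)O[Si](C(C)C)(C(C)C)O2
F8 | step 5 | acetoxy{[(3S)-6-methyl-2-[(1R)-4-methyl-5-oxocyclohex-3-en-1-yl]hepta-1,5-dien-3-yl]oxy}di(propan-2-yl)silane | CC1=CC[C@H](CC1=O)C(=C)[C@H](CC=C(C)C)O[Si](C(C)C)(C(C)C)OC(C)=O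
F9 | step 5 | (5R)-5-[(3S)-3-hydroxy-6-methylhepta-1,5-dien-2-yl]-2-methylcyclohex-2-en-1-one | CC1=CC[C@H](CC1=O)C(=C)[C@@H](O)CC=C(C)C
F10 | step 5 | (5S,6S)-6-hydroxy-5-[(3S)-3-hydroxy-6-methylhepta-1,5-dien-2-yl]-2-methylcyclohex-2-en-1-one | CC1=CC[C@H]([C@H](O)C1=O)C(=C)[C@@H](O)CC=C(C)C
F11 | step 7 | lithium (5R)-2-methyl-5-[(3R)-6-methyl-3-{[methyldi(propan-2-yl)silyl]oxy}hepta-1,5-dien-2-yl]cyclohex-1-en-1-olate | [Li+].CC1=C([O-])C[C@@H](CC1)C(=C)[C@@H](CC=C(C)C)O[Si](C)(C(C)C)C(C)C
F12 | step 7 | (5R)-2-methyl-5-[(3R)-6-methyl-3-{[methyldi(propan-2-yl)silyl]oxy}hepta-1,5-dien-2-yl]-2-(phenylselanyl)cyclohexan-1-one | CC1([Se]c2ccccc2)CC[C@H](CC1=O)C(=C)[C@@H](CC=C(C)C)O[Si](C)(C(C)C)C(C)C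
F13 | step 7 | (5R)-2-methyl-5-[(3R)-6-methyl-3-{[methyldi(propan-2-yl)silyl]oxy}hepta-1,5-dien-2-yl]-2-(phenylseleninyl)cyclohexan-1-one | CC1([Se](=O)c2ccccc2)CC[C@H](CC1=O)C(=C)[C@@H](CC=C(C)C)O[Si](C)(C(C)C)C(C)C
F14 | step 7 | (5R)-2-methyl-5-[(3R)-6-methyl-3-{[methyldi(propan-2-yl)silyl]oxy}hepta-1,5-dien-2-yl]cyclohex-2-en-1-one | CC1=CC[C@H](CC1=O)C(=C)[C@@H](CC=C(C)C)O[Si](C)(C(C)C)C(C)C
F15 | step 10 | (1S,6S)-3-methyl-6-[(3S)-6-methyl-3-{[(2Z)-2-methylbut-2-enoyl]oxy}hepta-1,5-dien-2-yl]-2-oxocyclohex-3-en-1-yl 2-(diphenoxyphosphoryl)propanoate | CC1=CC[C@H]([C@H](OC(=O)C(C)P(=O)(Oc2ccccc2)Oc2ccccc2)C1=O)C(=C)[C@@H](OC(=O)/C(C)=C\C)CC=C(C)C
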